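## Retrosynthetic overview

1. Feature (benzofuran numbering; ring A = dihydrofuran O1–C2–C3–C3a–C7a, ring B = cyclohexadiene C3a–C4–C5–C6–C7–C7a): C7 carries the 3-phenylpropanoyl ketone and C6 the hydroxyl, cis to each other. This is a β-hydroxy ketone, an aldol retron inside ring B.
2. Cutting C6–C7 (ring-closing boron aldol) opens ring B to a keto enal on ring A, with C7a–CH2–C(O)CH2CH2Ph and C3a–C(OMe)=CH–CHO. The enal is E by the CIP rules, with CHO and C3a on the same side of C4=C5.
3. The aldehyde is released last from an S-ethyl enethioate and the ketone from a silyl-masked carbinol. C4–C5–C6 grow from the C3a carboxyl by crossed Claisen homologation and O-methylation, all of which leave the aryl methyl ester untouched.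
4. Ring A comes from a [4+1] annulation of an arylidene β-keto ester (Knoevenagel) with a chiral ammonium acetonylide, which sets C2/C3 trans. MeMgBr on the C2 acetyl group gives CMe2OH.
5. Order of ring formation: the benzoate ring is bought, ring A is closed in step 7, ring B in step 16.

Key step: step 16

Assumption: the sense of induction of the alkaloid-bound ylide cannot be derived with certainty, so the quinidine series is written; if it gives the mirror-image ring A, the quinine series is used in steps 5–7.

Assumption: (−)-Ipc2BOTf (from (+)-α-pinene) is written because (−)-Ipc2B reagents add to the si face of aldehydes, which corresponds to 6R here; if the ring-closing case is mismatched, the (+)-reagent is used in the same step.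

Assumption: (−)-Ipc2BH (crystallised from (+)-α-pinene and BH3·SMe2) is taken as a stock reagent; compounds 14–23 are pairs of epimers at the side-chain carbinol, a centre that is erased in step 14.

Remark: Ar = 5-(methoxycarbonyl)-2-(triisopropylsilyloxy)phenyl.

## Route

**Step 1**
Reactants: 1 allyl acetoacetate; 2 3-phenylpropanal
Product: 4 allyl 5-hydroxy-3-oxo-7-phenylheptanoate (racemic), via dilithio dianion 3 (not isolated)
Conditions: LiN(i-Pr)2 (2.1 equiv), THF, 0 °C; 2, −78 °C; AcOH quench
Reagents that add atoms: none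
Why: γ-Aldol addition of an acetoacetate dianion, whose terminal carbanion is the more reactive site; the new carbinol centre is left uncontrolled because step 14 turns it into the ketone.

**Step 2**
Reactants: 4 allyl 5-hydroxy-3-oxo-7-phenylheptanoate
Product: 5 allyl 3-oxo-7-phenyl-5-(triethylsilyloxy)heptanoate (racemic)
Conditions: Et3SiCl, imidazole, CH2Cl2, 0 °C
Reagents that add atoms: chlorotriethylsilane, CC[Si](Cl)(CC)CC
Why: Standard silylation of a secondary alcohol, which keeps the δ-hydroxy β-keto ester from lactonising or dehydrating in the basic steps ahead; no stereocentre is touched.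

**Step 3**
Reactants: 6 methyl 3-formyl-4-hydroxybenzoate
Product: 7 methyl 3-formyl-4-(triisopropylsilyloxy)benzoate
Conditions: i-Pr3SiCl, imidazole, DMF, rt
Reagents that add atoms: chlorotriisopropylsilane, CC(C)[Si](Cl)(C(C)C)C(C)C
Why: Silylation of the phenol blocks coumarin formation in the next step, and the aryl TIPS ether should withstand the amine, carbonate, Grignard and mild acid conditions that follow.

**Step 4**
Reactants: 5 allyl 3-oxo-7-phenyl-5-(triethylsilyloxy)heptanoate; 7 methyl 3-formyl-4-(triisopropylsilyloxy)benzoate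
Product: 8 allyl 2-(Ar-methylidene)-3-oxo-7-phenyl-5-(triethylsilyloxy)heptanoate (E/Z mixture)
Conditions: piperidine (0.2 equiv), AcOH (0.2 equiv), 4 Å MS, toluene, 40 °C
Reagents that add atoms: none
Why: Knoevenagel condensation at the only doubly activated methylene of 5; the alkene geometry does not matter because this carbon becomes a planar enolate in step 7.

**Step 5**
Reactants: 9 quinidine
Product: 10 9-O-methylquinidine
Conditions: NaH, DMF, 0 °C; MeI (1.0 equiv), 0 °C
Reagents that add atoms: iodomethane, CI
Why: Williamson etherification of the C9 alkoxide, which outruns N-alkylation at 0 °C; capping the hydroxyl stops it from adding to the acetonyl ketone of the salt made next.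

**Step 6**
Reactants: 10 9-O-methylquinidine; 11 chloroacetone
Product: 12 N-(2-oxopropyl)-9-O-methylquinidinium chloride
Conditions: THF, 50 °C
Reagents that add atoms: none
Why: Menshutkin quaternisation at the quinuclidine nitrogen, which is far more nucleophilic than the quinoline nitrogen.

**Step 7**
Reactants: 8 arylidene β-keto ester; 12 N-(2-oxopropyl)-9-O-methylquinidinium chloride
Product: 14 allyl (4R,5R)-5-acetyl-4-Ar-2-[4-phenyl-2-(triethylsilyloxy)butyl]-4,5-dihydrofuran-3-carboxylate (trans), via ammonium ylide 13 (not isolated)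
Conditions: Cs2CO3, MeCN, 0 °C to rt
Reagents that add atoms: none
Why: Formal [4+1] ammonium-ylide annulation (Michael addition, then 5-exo-tet O-alkylation by the ketone enolate oxygen with loss of the amine); C3 is set in the conjugate addition under the alkaloid cage, and C2 follows in the invertive closure as the trans isomer, which is also the thermodynamic one because C2–H is enolisable next to the acetyl group.

**Step 8**
Reactants: 14 acetyl dihydrofuran
Product: 15 allyl (4R,5R)-4-Ar-5-(2-hydroxypropan-2-yl)-2-[4-phenyl-2-(triethylsilyloxy)butyl]-4,5-dihydrofuran-3-carboxylate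
Conditions: MeMgBr (1.2 equiv), THF, −78 °C; pH 7 buffer
Reagents that add atoms: methylmagnesium bromide, C[Mg]Br
Why: Grignard addition to an α-alkoxy methyl ketone, which at −78 °C is far more electrophilic than the benzoate or the vinylogous carbonate ester; no new stereocentre forms and C2 stops being epimerisable.

**Step 9**
Reactants: 15 tertiary alcohol
Product: 16 allyl (4R,5R)-4-Ar-2-[4-phenyl-2-(triethylsilyloxy)butyl]-5-[2-(triethylsilyloxy)propan-2-yl]-4,5-dihydrofuran-3-carboxylate
Conditions: Et3SiOTf, 2,6-lutidine, CH2Cl2, −78 to 0 °C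
Reagents that add atoms: triethylsilyl trifluoromethanesulfonate, CC[Si](CC)(CC)OS(=O)(=O)C(F)(F)F
Why: Silyl triflate silylation of a hindered tertiary alcohol, so that no free hydroxyl meets the enolates and the boron triflate used later.

**Step 10**
Reactants: 16 allyl ester
Product: 17 (4R,5R)-4-Ar-2-[4-phenyl-2-(triethylsilyloxy)butyl]-5-[2-(triethylsilyloxy)propan-2-yl]-4,5-dihydrofuran-3-carboxylic acid
Conditions: Pd(PPh3)4 (5 mol %), morpholine, THF, rt; pH 5 buffer wash
Reagents that add atoms: none
Why: Tsuji–Trost deallylation, in which zerovalent palladium ionises only the allyl ester and morpholine traps the allyl fragment; the methyl benzoate and the silyl ethers stay intact.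

**Step 11**
Reactants: 17 C3a carboxylic acid; 18 S-ethyl thioacetate
Product: 21 S-ethyl 3-oxo-3-{(4R,5R)-4-Ar-2-[4-phenyl-2-(triethylsilyloxy)butyl]-5-[2-(triethylsilyloxy)propan-2-yl]-4,5-dihydrofuran-3-yl}propanethioate, via acyl imidazolide 19 (not isolated), via lithium thioacetate enolate 20 (not isolated)
Conditions: 17, 1,1'-carbonyldiimidazole, THF, rt; added to 18 (3 equiv), LiN(SiMe3)2, THF, −78 °C; −78 to −40 °C; AcOH quench
Reagents that add atoms: none
Why: Crossed Claisen condensation through an acyl imidazolide, the only acyl donor in the molecule reactive enough for the thioester enolate at low temperature, so C5 and C6 are added without touching the methyl benzoate.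

**Step 12**
Reactants: 21 β-keto thioester
Product: 22 S-ethyl (E)-3-methoxy-3-{(4R,5R)-4-Ar-2-[4-phenyl-2-(triethylsilyloxy)butyl]-5-[2-(triethylsilyloxy)propan-2-yl]-4,5-dihydrofuran-3-yl}prop-2-enethioate
Conditions: Me2SO4, Cs2CO3, DMF, 0 °C
Reagents that add atoms: dimethyl sulfate, COS(=O)(=O)OC
Why: O-alkylation of a β-keto thioester enolate, in which the dissociated caesium enolate meets a hard electrophile at oxygen and its dipole-minimised W form gives the E enol ether (OMe anti to C=O, C3a cis to C=O), also the more stable isomer; with C6 at the acid level the methyl group can only end up on the C4 oxygen.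

**Step 13**
Reactants: 22 bis-TES enethioate
Product: 23 S-ethyl (E)-3-{(4R,5R)-4-Ar-2-(2-hydroxy-4-phenylbutyl)-5-[2-(triethylsilyloxy)propan-2-yl]-4,5-dihydrofuran-3-yl}-3-methoxyprop-2-enethioate
Conditions: PPTS (0.2 equiv), MeOH/CH2Cl2, 0 °C
Reagents that add atoms: none
Why: Acid-catalysed methanolysis of a silyl ether, in which the secondary TES ether on the open chain should go much faster than the congested tertiary TES ether and the acid-stable aryl TIPS ether; the acceptor-substituted dienol ether tolerates this weak acid.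

**Step 14**
Reactants: 23 secondary alcohol
Product: 24 S-ethyl (E)-3-{(4R,5R)-4-Ar-2-(2-oxo-4-phenylbutyl)-5-[2-(triethylsilyloxy)propan-2-yl]-4,5-dihydrofuran-3-yl}-3-methoxyprop-2-enethioate
Conditions: Dess–Martin periodinane, NaHCO3, CH2Cl2, 0 °C to rt
Reagents that add atoms: none
Why: Dess–Martin oxidation under buffered, near-neutral conditions merges both carbinol epimers into one ketone and spares the thioester and the enol ethers.

**Step 15**
Reactants: 24 keto enethioate
Product: 25 methyl 3-{(2R,3R)-4-[(E)-1-methoxy-3-oxoprop-1-enyl]-5-(2-oxo-4-phenylbutyl)-2-[2-(triethylsilyloxy)propan-2-yl]-2,3-dihydrofuran-3-yl}-4-(triisopropylsilyloxy)benzoate (keto enal)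
Conditions: Et3SiH (3 equiv), Pd/C (10 wt %), acetone, rt; filtration through Celite and pH 7-buffered silica, used at once
Reagents that add atoms: none
Why: Fukuyama reduction, in which zerovalent palladium inserts only into the acyl–sulfur bond and the silane delivers hydride, so the aldehyde appears next to a methyl ester and a ketone in a neutral medium that gives the acidic C7 methylene no occasion for a premature aldol condensation.

**Step 16**
Reactants: 25 keto enal
Product: 28 methyl 3-{(2R,3R,6R,7R)-6-hydroxy-4-methoxy-7-(3-phenylpropanoyl)-2-[2-(triethylsilyloxy)propan-2-yl]-2,3,6,7-tetrahydro-1-benzofuran-3-yl}-4-(triisopropylsilyloxy)benzoate, via Z-enol borinate 26 (not isolated), via boron aldolate 27 (not isolated)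
Conditions: (−)-Ipc2BH, TfOH, hexane, rt (gives (−)-Ipc2BOTf in the flask, 1.3 equiv); CH2Cl2, i-Pr2NEt (1.6 equiv), then 25, −78 °C, then −20 °C; pH 7 buffer, MeOH, 30% H2O2, 0 °C
Reagents that add atoms: none
Why: The boron triflate and the hindered amine remove a proton from C7, the only methylene that is both α to the ketone and vinylogously tied to the enal through C7a=C3a–C4=C5 (the CH2 on the phenethyl side is far less acidic, which secures the regioselectivity), and this should give the Z(O)-enol borinate 26. C7 then adds to C6 while boron bridges the enolate and aldehyde oxygens, and the six-membered O–B–O chelate 27 holds an adduct that could otherwise revert because the acceptor is an enal stabilised by two oxygen donors. The closest known reactions are the Ipc2BOTf-mediated syn aldol of ethyl ketones with enals (Paterson aldol) and ring-closing boron aldols of keto aldehydes. Ring B closes in the 6-(enolexo)-exo-trig mode, which needs CHO and C3a cis on C4=C5 as in 25, and any Z enal should be funnelled in because boron coordination lowers the rotation barrier of this push–pull bond. In the chair Zimmerman–Traxler array fused to the forming ring the Z-enolate holds C7a axial and C5 equatorial, the only pairing that the planar diene tether can span, and this sets C7 relative to C6 as the syn aldol, that is cis 6-OH/7-acyl. The absolute sense (6R,7R, both groups on the face of the C2 substituent and opposite to the C3 aryl) is set by the isopinocampheyl ligands through si-face attack on the aldehyde, since C2 and C3 are remote from C6/C7 and add little bias of their own, and the amine-buffered medium with a pH 7 oxidative work-up avoids dehydration to the arene.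

**Step 17**
Reactants: 28 bis-silyl ether
Product: 29 methyl 4-hydroxy-3-[(2R,3R,6R,7R)-6-hydroxy-2-(2-hydroxypropan-2-yl)-4-methoxy-7-(3-phenylpropanoyl)-2,3,6,7-tetrahydro-1-benzofuran-3-yl]benzoate (target)
Conditions: Bu4NF/AcOH (1:1), THF, 0 °C to rt; pH 7 buffer
Reagents that add atoms: none
Why: Fluoride desilylation buffered with acetic acid removes the aryl TIPS and tertiary TES groups near neutrality, so that neither retro-aldol or C7 epimerisation (base) nor ionisation of the allylic C6 hydroxyl (acid) should set in; no stereocentre is touched.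

## Compound list

1 | allyl acetoacetate | C=CCOC(=O)CC(C)=O | starting material
2 | 3-phenylpropanal | O=CCCc1ccccc1 | starting material
3 | dilithio dianion of allyl acetoacetate | C=CCOC([O-])=CC([O-])=C.[Li+].[Li+] | intermediate
4 | allyl 5-hydroxy-3-oxo-7-phenylheptanoate (racemic) | C=CCOC(=O)CC(=O)CC(O)CCc1ccccc1 | intermediate
5 | allyl 3-oxo-7-phenyl-5-(triethylsilyloxy)heptanoate (racemic) | C=CCOC(=O)CC(=O)CC(CCc1ccccc1)O[Si](CC)(CC)CC | intermediate
6 | methyl 3-formyl-4-hydroxybenzoate | COC(=O)c1ccc(O)c(C=O)c1 | starting material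
7 | methyl 3-formyl-4-(triisopropylsilyloxy)benzoate | COC(=O)c1ccc(O[Si](C(C)C)(C(C)C)C(C)C)c(C=O)c1 | intermediate
8 | arylidene β-keto ester (E/Z mixture) | COC(=O)c1ccc(O[Si](C(C)C)(C(C)C)C(C)C)c(C=C(C(=O)OCC=C)C(=O)CC(CCc2ccccc2)O[Si](CC)(CC)CC)c1 | intermediate
9 | quinidine | C=C[C@H]1CN2CC[C@H]1C[C@@H]2[C@@H](O)c1ccnc2ccc(OC)cc12 | starting material
10 | 9-O-methylquinidine | C=C[C@H]1CN2CC[C@H]1C[C@@H]2[C@@H](OC)c1ccnc2ccc(OC)cc12 | intermediate
11 | chloroacetone | CC(=O)CCl | starting material
12 | N-(2-oxopropyl)-9-O-methylquinidinium chloride | C=C[C@H]1C[N+]2(CC(C)=O)CC[C@H]1C[C@@H]2[C@@H](OC)c1ccnc2ccc(OC)cc12.[Cl-] | intermediate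
13 | ammonium acetonylide from 12 | C=C[C@H]1C[N+]2([CH-]C(C)=O)CC[C@H]1C[C@@H]2[C@@H](OC)c1ccnc2ccc(OC)cc12 | intermediate
14 | trans-(4R,5R) 5-acetyl dihydrofuran allyl ester | COC(=O)c1ccc(O[Si](C(C)C)(C(C)C)C(C)C)c([C@@H]2C(C(=O)OCC=C)=C(CC(CCc3ccccc3)O[Si](CC)(CC)CC)O[C@H]2C(C)=O)c1 | intermediate
15 | tertiary alcohol | COC(=O)c1ccc(O[Si](C(C)C)(C(C)C)C(C)C)c([C@@H]2C(C(=O)OCC=C)=C(CC(CCc3ccccc3)O[Si](CC)(CC)CC)O[C@H]2C(C)(C)O)c1 | intermediate
16 | bis-TES allyl ester | COC(=O)c1ccc(O[Si](C(C)C)(C(C)C)C(C)C)c([C@@H]2C(C(=O)OCC=C)=C(CC(CCc3ccccc3)O[Si](CC)(CC)CC)O[C@H]2C(C)(C)O[Si](CC)(CC)CC)c1 | intermediate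
17 | C3a carboxylic acid | COC(=O)c1ccc(O[Si](C(C)C)(C(C)C)C(C)C)c([C@@H]2C(C(=O)O)=C(CC(CCc3ccccc3)O[Si](CC)(CC)CC)O[C@H]2C(C)(C)O[Si](CC)(CC)CC)c1 | intermediate
18 | S-ethyl thioacetate | CCSC(C)=O | starting material
19 | acyl imidazolide of 17 | COC(=O)c1ccc(O[Si](C(C)C)(C(C)C)C(C)C)c([C@@H]2C(C(=O)n3ccnc3)=C(CC(CCc3ccccc3)O[Si](CC)(CC)CC)O[C@H]2C(C)(C)O[Si](CC)(CC)CC)c1 | intermediate
20 | lithium enolate of S-ethyl thioacetate | C=C([O-])SCC.[Li+] | intermediate
21 | β-keto thioester | COC(=O)c1ccc(O[Si](C(C)C)(C(C)C)C(C)C)c([C@@H]2C(C(=O)CC(=O)SCC)=C(CC(CCc3ccccc3)O[Si](CC)(CC)CC)O[C@H]2C(C)(C)O[Si](CC)(CC)CC)c1 | intermediate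
22 | (E)-β-methoxy enethioate, bis-TES | COC(=O)c1ccc(O[Si](C(C)C)(C(C)C)C(C)C)c([C@@H]2C(/C(OC)=C\C(=O)SCC)=C(CC(CCc3ccccc3)O[Si](CC)(CC)CC)O[C@H]2C(C)(C)O[Si](CC)(CC)CC)c1 | intermediate
23 | (E)-β-methoxy enethioate, free secondary alcohol | COC(=O)c1ccc(O[Si](C(C)C)(C(C)C)C(C)C)c([C@@H]2C(/C(OC)=C\C(=O)SCC)=C(CC(O)CCc3ccccc3)O[C@H]2C(C)(C)O[Si](CC)(CC)CC)c1 | intermediate
24 | keto enethioate | COC(=O)c1ccc(O[Si](C(C)C)(C(C)C)C(C)C)c([C@@H]2C(/C(OC)=C\C(=O)SCC)=C(CC(=O)CCc3ccccc3)O[C@H]2C(C)(C)O[Si](CC)(CC)CC)c1 | intermediate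
25 | keto enal (aldol precursor; E enal, CHO cis to C3a) | COC(=O)c1ccc(O[Si](C(C)C)(C(C)C)C(C)C)c([C@@H]2C(/C(OC)=C\C=O)=C(CC(=O)CCc3ccccc3)O[C@H]2C(C)(C)O[Si](CC)(CC)CC)c1 | intermediate
26 | Z(O)-enol diisopinocampheylborinate | COC(=O)c1ccc(O[Si](C(C)C)(C(C)C)C(C)C)c([C@@H]2C(/C(OC)=C\C=O)=C(/C=C(\OB([C@@H]3C[C@@H]4C[C@H]([C@H]3C)C4(C)C)[C@@H]3C[C@@H]4C[C@H]([C@H]3C)C4(C)C)CCc3ccccc3)O[C@H]2C(C)(C)O[Si](CC)(CC)CC)c1 | intermediate
27 | boron aldolate (chelated to the ketone oxygen) | COC(=O)c1ccc(O[Si](C(C)C)(C(C)C)C(C)C)c([C@@H]2C3=C(O[C@H]2C(C)(C)O[Si](CC)(CC)CC)[C@H](C(=O)CCc4ccccc4)[C@H](OB([C@@H]4C[C@@H]5C[C@H]([C@H]4C)C5(C)C)[C@@H]4C[C@@H]5C[C@H]([C@H]4C)C5(C)C)C=C3OC)c1 | intermediate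
28 | bis-silyl ether of the target (2R,3R,6R,7R) | COC(=O)c1ccc(O[Si](C(C)C)(C(C)C)C(C)C)c([C@@H]2C3=C(O[C@H]2C(C)(C)O[Si](CC)(CC)CC)[C@H](C(=O)CCc4ccccc4)[C@H](O)C=C3OC)c1 | intermediate
29 | CNP0080427.3 (2R,3R,6R,7R) | COC(=O)c1ccc(O)c([C@@H]2C3=C(O[C@H]2C(C)(C)O)[C@H](C(=O)CCc2ccccc2)[C@H](O)C=C3OC)c1 | target

## Step count and risks

Total step count: 17. Longest linear sequence: 14 (steps 1, 2, 4 and 7–17).

**Step 16.**
- The addition may stall or revert, because the acceptor is an enal stabilised by two oxygen donors.
- The aldolate may lose water to the arene during work-up.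
- The facial selectivity may be poor if ligand and substrate are mismatched.
- A prototropic shift of C7a=C3a to the exocyclic position may also occur in 25, although it leads to the same enolate.

The fallback forms the same C6–C7 bond by a silyl-trapped pericyclic closure instead of a metal-enolate addition. It sets out from 25 and comes back at 29. Treating 25 with Et3SiOTf and Et3N in CH2Cl2 at −78 °C should silylate the most basic oxygen (the aldehyde) and remove a C7 proton, giving the 6-(triethylsilyloxy) triene F1. On warming, its termini C6 and C7 should join by a disrotatory six-electron electrocyclisation. Both terminal substituents point outward, so they become cis. The product is the tris-silyl ether F2, in which the aldol can no longer revert. The two cis diastereomers would be separated on buffered silica, and the conditions of step 17 then remove all three silyl groups to give 29.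

**Step 7.**
- Asymmetric induction by the alkaloid may be low.
- The enolate may close through carbon to a cyclopropane instead of through oxygen.
- The ortho silyloxy group may slow the conjugate addition.

The fallback reverses the roles of the partners. It sets out from 7 and 5 and comes back at 14. Wittig olefination of 7 with Ph3P=C(Br)C(O)CH3 should give the (Z)-α-bromo enone F3. The β-keto ester 5 is then added to F3 under a quinine- or quinidine-derived tertiary-amine squaramide catalyst (the pseudoenantiomer that gives (4R,5R)-14), with K2CO3 as the acid scavenger. This is an enantioselective Michael addition followed by O-alkylation of the enol with loss of bromide. The epimerisable C2 centre should again settle trans, giving 14.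

**Step 11.**
- Acyl transfer from the hindered, donor-deactivated imidazolide may be too slow.
- The thioacetate enolate may then act as a base at C7 or condense with itself.

The fallback goes through an acylketene. It sets out from 17 and comes back at 21. Coupling of 17 with Meldrum's acid (EDC·HCl, DMAP, CH2Cl2) should give the acyl Meldrum's acid F4. Thermolysis of F4 with EtSH in toluene (sealed tube, 90 °C) releases the acylketene, which the thiol traps as 21.

## Further compounds

F1 | step 16 | 6-(triethylsilyloxy) triene from 25 | COC(=O)c1ccc(O[Si](C(C)C)(C(C)C)C(C)C)c([C@@H]2/C(=C(OC)/C=C/O[Si](CC)(CC)CC)/C(=C/C(=O)CCc3ccccc3)O[C@H]2C(C)(C)O[Si](CC)(CC)CC)c1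
F2 | step 16 | tris-silyl ether (6-O-triethylsilyl ether of 28) | COC(=O)c1ccc(O[Si](C(C)C)(C(C)C)C(C)C)c([C@@H]2C3=C(O[C@H]2C(C)(C)O[Si](CC)(CC)CC)[C@H](C(=O)CCc4ccccc4)[C@H](O[Si](CC)(CC)CC)C=C3OC)c1
F3 | step 7 | methyl 3-[(Z)-2-bromo-3-oxobut-1-enyl]-4-(triisopropylsilyloxy)benzoate | CC(=O)/C(Br)=C/c1cc(C(=O)OC)ccc1O[Si](C(C)C)(C(C)C)C(C)C
F4 | step 11 | acyl Meldrum's acid of 17 (enol form) | COC(=O)c1ccc(O[Si](C(C)C)(C(C)C)C(C)C)c([C@@H]2C(C(O)=C3C(=O)OC(C)(C)OC3=O)=C(CC(CCc3ccccc3)O[Si](CC)(CC)CC)O[C@H]2C(C)(C)O[Si](CC)(CC)CC)c1
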